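## Retrosynthetic overview
1. Target 8, read as (R), comes from 7 by one global hydrogenolysis of three O-benzyl ethers and the benzyl ester. This releases the open acid rather than the 7-O-lactone.
2. The key disconnection is the C8–C(sp3) bond with reversed polarity, not the usual conjugate addition or Friedel–Crafts hydroarylation of a cinnamate. The 8-iodoflavone 3 is the electrophile, the enantioenriched secondary benzylic trifluoroborate 6 is the nucleophile, and they join in a stereoinvertive Suzuki–Miyaura coupling.
3. 6 comes from benzyl cinnamate 4 by copper-catalysed asymmetric β-borylation. The only stereocentre is set on this small fragment, and its ee can be raised by crystallisation.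
4. 3 comes from apigenin 1 by perbenzylation and C8-selective iodination.
5. No ring is built. Rings A, B and C arrive intact with apigenin, and the phenyl ring arrives with the cinnamate.

Assumption: the (R,Sp)-ferrocenyl diphosphine/CuCl catalyst of step 3 is taken to give the (S)-boronate from the (E)-cinnamate; an aliquot is oxidised to the known β-hydroxy ester to check this, and if the sense is opposite the equally available mirror-image ligand is used with nothing else changed.

## Route

Step 1
Reactants: 1 apigenin (5,7,4'-trihydroxyflavone)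
Product: 2 5,7,4'-tri-O-benzylapigenin
Conditions: BnBr (4.5 equiv), K2CO3 (6 equiv), Bu4NI (10 mol %), DMF, 80 °C, 16 h
Reagents that add atoms: benzyl bromide, BrCc1ccccc1
Why: Williamson ether synthesis, in which excess BnBr and K2CO3 alkylate the acidic 7- and 4'-phenols quickly and at 80 °C also the chelated 5-OH, so that no acidic proton is left for the metal-catalysed steps and the flavone becomes soluble; no stereocentre is involved.

Step 2
Reactants: 2 5,7,4'-tri-O-benzylapigenin
Product: 3 5,7,4'-tri-O-benzyl-8-iodoapigenin
Conditions: NIS (1.05 equiv), TFA (10 mol %), CH2Cl2/MeCN, 0 °C to rt, dark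
Reagents that add atoms: N-iodosuccinimide, O=C1CCC(=O)N1I
Why: Electrophilic aromatic iodination (SEAr) on ring A, the most electron-rich ring, where fully O-alkylated 5,7-dioxygenated flavones react at C8 because it is para to the 5-alkoxy group and flanked only by the ring oxygen and one benzyloxy group, whereas C6 is wedged between two benzyloxy groups.

Step 3
Reactants: 4 benzyl (E)-cinnamate
Product: 5 benzyl (3S)-3-phenyl-3-(4,4,5,5-tetramethyl-1,3,2-dioxaborolan-2-yl)propanoate
Conditions: CuCl (3 mol %), NaOt-Bu (3 mol %), (R)-1-[(Sp)-2-(diphenylphosphino)ferrocenyl]ethyldicyclohexylphosphine (Josiphos type, 3 mol %), B2pin2 (1.1 equiv), BnOH (2 equiv), THF, rt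
Reagents that add atoms: bis(pinacolato)diboron, CC1(C)OB(OC1(C)C)B1OC(C)(C)C(C)(C)O1
Why: Copper-catalysed asymmetric conjugate borylation (β-borylation of an enoate), in which the chiral LCu–Bpin species adds to one enantioface of the (E)-enoate with boron going to the benzylic carbon and the alcohol protonates the copper enolate, so the only stereocentre of the synthesis is set here as (S), and benzyl alcohol as proton source rules out ester scrambling.

Step 4
Reactants: 5 benzyl (3S)-3-phenyl-3-(pinacolboryl)propanoate
Product: 6 potassium [(1S)-3-(benzyloxy)-3-oxo-1-phenylpropyl]trifluoroborate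
Conditions: KHF2 (4.5 M aq, 4 equiv), MeOH, 0 °C to rt; evaporate, extract with hot acetone, precipitate with Et2O, recrystallise
Reagents that add atoms: potassium hydrogen difluoride, F.[F-].[K+]
Why: Boronate-to-trifluoroborate exchange with KHF2 takes place at boron only, so the C–B stereocentre is untouched, and the crystalline salt can be recrystallised to raise the ee before the key step.

Step 5
Reactants: 3 5,7,4'-tri-O-benzyl-8-iodoapigenin, 6 potassium [(1S)-3-(benzyloxy)-3-oxo-1-phenylpropyl]trifluoroborate (1.5 equiv)
Product: 7 benzyl (3R)-3-[5,7-bis(benzyloxy)-2-(4-benzyloxyphenyl)-4-oxo-4H-chromen-8-yl]-3-phenylpropanoate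
Conditions: Pd(OAc)2 (10 mol %), XPhos (20 mol %), K2CO3 (3 equiv), CPME/H2O 7:1, degassed, 90 °C, 24 h
Reagents that add atoms: none
Why: Stereospecific Suzuki–Miyaura sp2–sp3 cross-coupling, in which zerovalent palladium bearing the bulky biaryl phosphine inserts into the hindered C8–I bond, the β-ester carbonyl binds to boron so that the benzylic carbon is handed to divalent arylpalladium from the face opposite to boron (open SE2 transmetalation with inversion, the course established for secondary β-trifluoroborato amides and esters), the same carbonyl then blocks the site needed for β-hydride elimination, and fast reductive elimination from the crowded complex turns (S)-6 into (R)-7.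

Step 6
Reactants: 7 benzyl (3R)-3-[5,7-bis(benzyloxy)-2-(4-benzyloxyphenyl)-4-oxo-4H-chromen-8-yl]-3-phenylpropanoate
Product: 8 (3R)-3-[5,7-dihydroxy-2-(4-hydroxyphenyl)-4-oxo-4H-chromen-8-yl]-3-phenylpropanoic acid (target)
Conditions: H2 (1 atm), 10 % Pd/C, THF/MeOH 1:1, rt; filter, concentrate below 30 °C
Reagents that add atoms: none
Why: Catalytic hydrogenolysis of the three aryl benzyl ethers and the benzyl ester under neutral conditions releases the triphenol acid directly in its open form with no acid or heat to close the 7-O-lactone, while the pyranone C2=C3 bond and the C–C bonds of the diarylmethine stereocentre are inert at 1 atm, so (R) is retained.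

## Compound list
1 | apigenin | O=c1cc(-c2ccc(O)cc2)oc2cc(O)cc(O)c12 | starting material
2 | 5,7,4'-tri-O-benzylapigenin | O=c1cc(-c2ccc(OCc3ccccc3)cc2)oc2cc(OCc3ccccc3)cc(OCc3ccccc3)c12 | intermediate
3 | 5,7,4'-tri-O-benzyl-8-iodoapigenin | O=c1cc(-c2ccc(OCc3ccccc3)cc2)oc2c(I)c(OCc3ccccc3)cc(OCc3ccccc3)c12 | intermediate
4 | benzyl (E)-cinnamate | O=C(OCc1ccccc1)/C=C/c1ccccc1 | starting material
5 | benzyl (3S)-3-phenyl-3-(4,4,5,5-tetramethyl-1,3,2-dioxaborolan-2-yl)propanoate | O=C(OCc1ccccc1)C[C@@H](c1ccccc1)B1OC(C)(C)C(C)(C)O1 | intermediate
6 | potassium [(1S)-3-(benzyloxy)-3-oxo-1-phenylpropyl]trifluoroborate | O=C(OCc1ccccc1)C[C@@H](c1ccccc1)[B-](F)(F)F.[K+] | intermediate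
7 | benzyl (3R)-3-[5,7-bis(benzyloxy)-2-(4-benzyloxyphenyl)-4-oxo-4H-chromen-8-yl]-3-phenylpropanoate | O=C(OCc1ccccc1)C[C@H](c1ccccc1)c1c(OCc2ccccc2)cc(OCc2ccccc2)c2c(=O)cc(-c3ccc(OCc4ccccc4)cc3)oc12 | intermediate
8 | (3R)-3-[5,7-dihydroxy-2-(4-hydroxyphenyl)-4-oxo-4H-chromen-8-yl]-3-phenylpropanoic acid | O=C(O)C[C@H](c1ccccc1)c1c(O)cc(O)c2c(=O)cc(-c3ccc(O)cc3)oc12 | target

## Step count and risks
Total step count: 6. Longest linear sequence: 4 steps (1 → 2 → 3 → 7 → 8, or equally 4 → 5 → 6 → 7 → 8).

**Step 5 (highest risk).** The aryl iodide carries two ortho oxygen substituents and the boron partner is secondary and benzylic.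
- Transmetalation may be slow.
- The trifluoroborate may protodeboronate.
- β-Hydride elimination may lead back to 4.
- Stereochemical fidelity may be partly lost.

The fallback sets out from 3 and comes back at 7. It moves the stereo-defining event onto the flavone. A Mizoroki–Heck reaction of 3 with benzyl acrylate (Pd(OAc)2, P(o-tol)3, K2CO3, DMF, 100 °C) gives benzyl (E)-3-[5,7-bis(benzyloxy)-2-(4-benzyloxyphenyl)-4-oxo-4H-chromen-8-yl]acrylate F1. A Hayashi–Miyaura 1,4-addition of the unhindered PhB(OH)2 follows ([Rh(C2H4)2Cl]2 with a chiral bicyclo[2.2.2]octadiene or BINAP ligand of the hand that gives (R), aq KOH, dioxane, 40 °C). It forms the Ph–C bond and the stereocentre and delivers 7. The β,β-disubstituted flavone enone does not compete as an acceptor.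

**Step 2.** Some C6-iodide, 6,8-diiodide or iodination of ring B ortho to the 4'-benzyloxy group may form, and the isomers may be hard to separate. The fallback sets out from 1 and comes back at 3. It reverses the order of events so that electronic direction by the free phenols controls the site instead of sterics. Apigenin is treated with NIS (1 equiv) in DMF at rt under neutral conditions. Attack then goes ortho to the 7-OH and para to the 5-OH, as in Mannich reactions of 5,7-dihydroxyflavones, and gives 8-iodoapigenin F2. This is purified by crystallisation and perbenzylated (BnBr, K2CO3, DMF, 80 °C) to 3.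

**Step 6.** The C2=C3 bond may be over-reduced to the flavanone, the hindered 5- and 7-benzyl ethers may cleave slowly, or the lactone may close on concentration. The fallback sets out from 7 and comes back at 8 and uses no reductant. Saponification (LiOH, THF/H2O, rt) gives (3R)-3-[5,7-bis(benzyloxy)-2-(4-benzyloxyphenyl)-4-oxo-4H-chromen-8-yl]-3-phenylpropanoic acid F3. Lewis-acid dealkylation with BCl3 and pentamethylbenzene as cation scavenger (CH2Cl2, −78 °C, cold aqueous quench) removes the three aryl benzyl ethers and gives 8.

## Further compounds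
F1 | step 5 | benzyl (E)-3-[5,7-bis(benzyloxy)-2-(4-benzyloxyphenyl)-4-oxo-4H-chromen-8-yl]acrylate | O=C(OCc1ccccc1)/C=C/c1c(OCc2ccccc2)cc(OCc2ccccc2)c2c(=O)cc(-c3ccc(OCc4ccccc4)cc3)oc12
F2 | step 2 | 8-iodoapigenin | O=c1cc(-c2ccc(O)cc2)oc2c(I)c(O)cc(O)c12
F3 | step 6 | (3R)-3-[5,7-bis(benzyloxy)-2-(4-benzyloxyphenyl)-4-oxo-4H-chromen-8-yl]-3-phenylpropanoic acid | O=C(O)C[C@H](c1ccccc1)c1c(OCc2ccccc2)cc(OCc2ccccc2)c2c(=O)cc(-c3ccc(OCc4ccccc4)cc3)oc12
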